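The target, 13,14-dihydro-19(R)-hydroxy-PGE2, is cut at C7–C8 and C12–C13. The structural handle is the pair of neighbouring cyclopentane carbons C8 and C12, each next to an oxygen-bearing carbon (C9, C11) with both oxygens on the same ring face, plus the saturated C13–C14 link. A 2-iodoacetal hung on the C9 oxygen of a cis-4-silyloxycyclopent-2-enol sends a C7 radical onto C8, closing a cis-fused tetrahydrofuran, and the C12 radical born there is intercepted by the CH2 terminus of a chiral silyloxy enynone. In one operation this makes one ring, two C–C bonds and the C8 and C12 stereocentres, leaving a masked C6 aldehyde and a C15 ynone.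

Key step: step 8

Remark: prostanoid numbering is used throughout (C1 = carboxyl carbon, C20 = terminal methyl). The acetal carbon C6 in 5 and 14–18 and the carbinol carbon C3 of 12 are carried as epimer mixtures, because both end as sp2 carbons.

Step 1
Reactants: 1 (1R,4S)-cis-4-acetoxycyclopent-2-en-1-ol
Product: 2 (1S,4R)-cis-4-(tert-butyldimethylsilyloxy)cyclopent-2-en-1-yl acetate
Conditions: TBSCl, imidazole, DMF, 0 °C to rt
Reagents that add atoms: tert-butyldimethylsilyl chloride (TBSCl), CC(C)(C)[Si](C)(C)Cl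
Why: Imidazole-promoted silylation of the only free hydroxyl places the silyl ether on the future C11, whose R configuration is already that of the target, while the acetate marks the future C9.

Step 2
Reactants: 2 (1S,4R)-cis-4-(tert-butyldimethylsilyloxy)cyclopent-2-en-1-yl acetate
Product: 3 (1S,4R)-cis-4-(tert-butyldimethylsilyloxy)cyclopent-2-en-1-ol
Conditions: K2CO3 (cat.), MeOH, 0 °C to rt
Reagents that add atoms: none
Why: Base-catalysed transesterification with methanol should free the future C9 hydroxyl without touching the silyl ether or either stereocentre.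

Step 3
Reactants: 3 (1S,4R)-cis-4-(tert-butyldimethylsilyloxy)cyclopent-2-en-1-ol, 4 ethyl vinyl ether
Product: 5 iodoacetal tert-butyl{[(1R,4S)-4-(1-ethoxy-2-iodoethoxy)cyclopent-2-en-1-yl]oxy}dimethylsilane (both C6 epimers)
Conditions: N-iodosuccinimide, 4 (3 equiv), CH2Cl2, −20 °C to rt
Reagents that add atoms: N-iodosuccinimide, O=C1CCC(=O)N1I
Why: Haloacetal formation (Ueno–Stork type): the iodonium ion of the electron-rich vinyl ether is opened at its oxocarbenium carbon by the allylic alcohol, the ring alkene being far less nucleophilic, so the C9 oxygen should acquire the C6–C7 iodoacetal tether.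

Step 4
Reactants: 6 (R)-propylene oxide, 7 lithium acetylide–ethylenediamine complex
Product: 8 (R)-pent-4-yn-2-ol
Conditions: LiC≡CH·H2NCH2CH2NH2, DMSO, 5 °C to rt; then H2O
Reagents that add atoms: none
Why: SN2 opening of the epoxide at its unsubstituted carbon by acetylide leaves the C–O stereocentre untouched, so the R carbinol centre becomes C19.

Step 5
Reactants: 8 (R)-pent-4-yn-2-ol
Product: 9 (R)-tert-butyldimethyl(pent-4-yn-2-yloxy)silane
Conditions: TBSCl, imidazole, CH2Cl2, rt
Reagents that add atoms: tert-butyldimethylsilyl chloride (TBSCl), CC(C)(C)[Si](C)(C)Cl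
Why: Imidazole-promoted silylation of a secondary alcohol protects the C19 oxygen for all later steps.

Step 6
Reactants: 9 (R)-tert-butyldimethyl(pent-4-yn-2-yloxy)silane, 10 acrolein
Product: 12 (7R)-7-(tert-butyldimethylsilyloxy)oct-1-en-4-yn-3-ol (both C3 epimers), via lithium acetylide 11 (not isolated)
Conditions: n-BuLi, THF, −78 °C; then 10, −78 °C; then H2O
Reagents that add atoms: none
Why: Deprotonation of the terminal alkyne and kinetic 1,2-addition of the hard lithium acetylide to the aldehyde carbon of acrolein should give the bis-activated carbinol, whose C3 configuration is irrelevant because it is oxidised next.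

Step 7
Reactants: 12 (7R)-7-(tert-butyldimethylsilyloxy)oct-1-en-4-yn-3-ol
Product: 13 (R)-7-(tert-butyldimethylsilyloxy)oct-1-en-4-yn-3-one
Conditions: activated MnO2 (excess), CH2Cl2, rt; filtered, kept cold in solution and used at once
Reagents that add atoms: none
Why: MnO2 oxidises the doubly activated (allylic and propargylic) carbinol under neutral conditions, which suits the polymerisation-prone cross-conjugated enynone.

Step 8
Reactants: 5 iodoacetal tert-butyl{[(1R,4S)-4-(1-ethoxy-2-iodoethoxy)cyclopent-2-en-1-yl]oxy}dimethylsilane, 13 (R)-7-(tert-butyldimethylsilyloxy)oct-1-en-4-yn-3-one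
Product: 14 (3aR,4R,5R,6aS)-5-(tert-butyldimethylsilyloxy)-4-[(7R)-7-(tert-butyldimethylsilyloxy)-3-oxooct-4-yn-1-yl]-2-ethoxyhexahydro-2H-cyclopenta[b]furan (C2 epimers; prostanoid centres 8R,9S,11R,12R,19R)
Conditions: Bu3SnH (1.3 equiv) and AIBN (0.15 equiv) added by syringe pump over 5 h, 13 (4 equiv), degassed PhMe (0.02 M), 80 °C
Reagents that add atoms: none
Why: Bu3Sn• takes iodine from 5, the C7 radical adds to C8 of the ring alkene, the C12 radical so formed adds to the CH2 terminus of 13, and the C14 α-keto radical takes hydrogen from Bu3SnH to carry the chain. The closest known reaction type is the haloacetal (Ueno–Stork) tin hydride radical cyclisation with intermolecular capture of the cyclised radical by an electron-poor alkene. The tetrahydrofuran ring closes in the 5-exo-trig mode, 6-endo attack at C12 being slower. C8 is fixed by the tether, because the O–C6 link from the α-oriented C9 oxygen can bring C7 only to the α face (cis fusion), and C12 is fixed by the substrate, the acceptor approaching the β face anti to both the new C7 branch and the C11 silyl ether. The step needs C–C capture at the vinyl group to beat hydrogen transfer to C12 and attack at the alkyne; the nucleophilic secondary radical is matched with the unhindered, electron-poor CH2 terminus, and slow stannane addition with excess 13 keeps the hydride concentration low. Iodine abstraction by the stannyl radical is faster than its addition to the ynone, so the acceptor should survive while 5 is present.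

Step 9
Reactants: 14 bicyclic ynone acetal
Product: 15 (3aR,4R,5R,6aS)-5-(tert-butyldimethylsilyloxy)-4-[(3R,7R)-7-(tert-butyldimethylsilyloxy)-3-hydroxyoct-4-yn-1-yl]-2-ethoxyhexahydro-2H-cyclopenta[b]furan
Conditions: amido complex Ru[(R,R)-TsNCH(Ph)CH(Ph)NH](p-cymene) (3 mol %; preformed from RuCl[(R,R)-TsDPEN](p-cymene) and KOH, washed base-free), i-PrOH, rt
Reagents that add atoms: none
Why: Noyori-type asymmetric transfer hydrogenation of an α,β-acetylenic ketone is reagent-controlled, and the (R,R) ligand should deliver hydride to give the R propargylic carbinol (the alkynyl group taking the place of the aryl group of aryl ketones), which is the spatial arrangement called 15S once C16–C17 is saturated.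

Step 10
Reactants: 15 propargylic alcohol
Product: 16 (3aR,4R,5R,6aS)-4-[(3R,7R)-3,7-bis(tert-butyldimethylsilyloxy)oct-4-yn-1-yl]-5-(tert-butyldimethylsilyloxy)-2-ethoxyhexahydro-2H-cyclopenta[b]furan
Conditions: TBSCl, imidazole, DMF, rt
Reagents that add atoms: tert-butyldimethylsilyl chloride (TBSCl), CC(C)(C)[Si](C)(C)Cl
Why: Imidazole-promoted silylation is non-acidic and spares the acetal, and capping C15 before hydrogenation prevents metal-induced isomerisation or C–O hydrogenolysis at the propargylic centre.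

Step 11
Reactants: 16 tris-silyl alkyne acetal
Product: 17 (3aR,4R,5R,6aS)-4-[(3S,7R)-3,7-bis(tert-butyldimethylsilyloxy)octyl]-5-(tert-butyldimethylsilyloxy)-2-ethoxyhexahydro-2H-cyclopenta[b]furan
Conditions: H2 (1 atm), 10% Pd/C, EtOAc, rt
Reagents that add atoms: none
Why: Heterogeneous hydrogenation saturates the only C–C multiple bond while acetal and silyl ethers are inert in neutral EtOAc, and no stereocentre is touched (the C15 descriptor changes from R to S only through the change in CIP ranking).

Step 12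
Reactants: 17 saturated tris-silyl acetal
Product: 18 lactol (3aR,4R,5R,6aS)-4-[(3S,7R)-3,7-bis(tert-butyldimethylsilyloxy)octyl]-5-(tert-butyldimethylsilyloxy)hexahydro-2H-cyclopenta[b]furan-2-ol (both anomers)
Conditions: PPTS (0.3 equiv), acetone/H2O (4:1), 45 °C, stopped at full conversion
Reagents that add atoms: water, O
Why: Mild acid hydrolysis of the 2-alkoxytetrahydrofuran acetal through its five-ring oxocarbenium ion belongs to the same reactivity class as THP ether cleavage, which PPTS achieves routinely in the presence of secondary TBS ethers.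

Step 13
Reactants: 18 lactol, 19 (4-carboxybutyl)triphenylphosphonium bromide
Product: 21 (Z)-7-[(1R,2R,3R,5S)-2-[(3S,7R)-3,7-bis(tert-butyldimethylsilyloxy)octyl]-3-(tert-butyldimethylsilyloxy)-5-hydroxycyclopentyl]hept-5-enoic acid, via phosphorus ylide 20 (not isolated)
Conditions: 19 (3 equiv), KOtBu (6 equiv), THF, 0 °C; then 18, 0 °C to rt; aq. NaH2PO4 work-up
Reagents that add atoms: none
Why: Wittig olefination of the lactol through its hydroxy aldehyde form with the non-stabilised ylide should give the 5Z alkene under kinetic control and release C9–OH as the only free hydroxyl, low temperature and a small excess of base limiting silyl migration from O11 to O9.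

Step 14
Reactants: 21 9-hydroxy tris-silyl acid
Product: 22 (Z)-7-[(1R,2R,3R)-2-[(3S,7R)-3,7-bis(tert-butyldimethylsilyloxy)octyl]-3-(tert-butyldimethylsilyloxy)-5-oxocyclopentyl]hept-5-enoic acid
Conditions: Dess–Martin periodinane (1.5 equiv), CH2Cl2, 0 °C to rt; aq. Na2S2O3/NaHCO3 work-up
Reagents that add atoms: none
Why: Dess–Martin oxidation of the single free secondary alcohol should give the C9 ketone under base-free conditions that tolerate the carboxylic acid and the Z alkene and avoid β-elimination of the C11 silyloxy group or epimerisation at C8.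

Step 15
Reactants: 22 tris-silyl keto acid
Product: 23 (Z)-7-[(1R,2R,3R)-3-hydroxy-2-[(3S,7R)-3,7-dihydroxyoctyl]-5-oxocyclopentyl]hept-5-enoic acid (13,14-dihydro-19(R)-hydroxy-PGE2)
Conditions: HF·pyridine, MeCN, 0 °C to rt
Reagents that add atoms: none
Why: Buffered fluoride cleavage of the three secondary TBS ethers is the standard mild end-game for PGE-type β-hydroxy ketones and avoids the base-induced dehydration to the cyclopentenone.

Compound list
1 | (1R,4S)-cis-4-acetoxycyclopent-2-en-1-ol | CC(=O)O[C@H]1C[C@@H](O)C=C1 | starting material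
2 | (1S,4R)-cis-4-(tert-butyldimethylsilyloxy)cyclopent-2-en-1-yl acetate | CC(=O)O[C@H]1C[C@@H](O[Si](C)(C)C(C)(C)C)C=C1 | intermediate
3 | (1S,4R)-cis-4-(tert-butyldimethylsilyloxy)cyclopent-2-en-1-ol | O[C@H]1C[C@@H](O[Si](C)(C)C(C)(C)C)C=C1 | intermediate
4 | ethyl vinyl ether | C=COCC | starting material
5 | tert-butyl{[(1R,4S)-4-(1-ethoxy-2-iodoethoxy)cyclopent-2-en-1-yl]oxy}dimethylsilane (both C6 epimers) | CCOC(CI)O[C@H]1C[C@@H](O[Si](C)(C)C(C)(C)C)C=C1 | intermediate
6 | (R)-propylene oxide | C[C@@H]1CO1 | starting material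
7 | lithium acetylide–ethylenediamine complex | [Li+].[C-]#C.NCCN | starting material
8 | (R)-pent-4-yn-2-ol | C#CC[C@@H](C)O | intermediate
9 | (R)-tert-butyldimethyl(pent-4-yn-2-yloxy)silane | C#CC[C@@H](C)O[Si](C)(C)C(C)(C)C | intermediate
10 | acrolein | C=CC=O | starting material
11 | [(4R)-4-(tert-butyldimethylsilyloxy)pent-1-yn-1-yl]lithium | [Li]C#CC[C@@H](C)O[Si](C)(C)C(C)(C)C | intermediate
12 | (7R)-7-(tert-butyldimethylsilyloxy)oct-1-en-4-yn-3-ol (both C3 epimers) | C=CC(O)C#CC[C@@H](C)O[Si](C)(C)C(C)(C)C | intermediate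
13 | (R)-7-(tert-butyldimethylsilyloxy)oct-1-en-4-yn-3-one | C=CC(=O)C#CC[C@@H](C)O[Si](C)(C)C(C)(C)C | intermediate
14 | (3aR,4R,5R,6aS)-5-(tert-butyldimethylsilyloxy)-4-[(7R)-7-(tert-butyldimethylsilyloxy)-3-oxooct-4-yn-1-yl]-2-ethoxyhexahydro-2H-cyclopenta[b]furan (C2 epimers) | CCOC1C[C@@H]2[C@@H](CCC(=O)C#CC[C@@H](C)O[Si](C)(C)C(C)(C)C)[C@H](O[Si](C)(C)C(C)(C)C)C[C@@H]2O1 | intermediate
15 | (3aR,4R,5R,6aS)-5-(tert-butyldimethylsilyloxy)-4-[(3R,7R)-7-(tert-butyldimethylsilyloxy)-3-hydroxyoct-4-yn-1-yl]-2-ethoxyhexahydro-2H-cyclopenta[b]furan | CCOC1C[C@@H]2[C@@H](CC[C@@H](O)C#CC[C@@H](C)O[Si](C)(C)C(C)(C)C)[C@H](O[Si](C)(C)C(C)(C)C)C[C@@H]2O1 | intermediate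
16 | (3aR,4R,5R,6aS)-4-[(3R,7R)-3,7-bis(tert-butyldimethylsilyloxy)oct-4-yn-1-yl]-5-(tert-butyldimethylsilyloxy)-2-ethoxyhexahydro-2H-cyclopenta[b]furan | CCOC1C[C@@H]2[C@@H](CC[C@@H](O[Si](C)(C)C(C)(C)C)C#CC[C@@H](C)O[Si](C)(C)C(C)(C)C)[C@H](O[Si](C)(C)C(C)(C)C)C[C@@H]2O1 | intermediate
17 | (3aR,4R,5R,6aS)-4-[(3S,7R)-3,7-bis(tert-butyldimethylsilyloxy)octyl]-5-(tert-butyldimethylsilyloxy)-2-ethoxyhexahydro-2H-cyclopenta[b]furan | CCOC1C[C@@H]2[C@@H](CC[C@@H](O[Si](C)(C)C(C)(C)C)CCC[C@@H](C)O[Si](C)(C)C(C)(C)C)[C@H](O[Si](C)(C)C(C)(C)C)C[C@@H]2O1 | intermediate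
18 | (3aR,4R,5R,6aS)-4-[(3S,7R)-3,7-bis(tert-butyldimethylsilyloxy)octyl]-5-(tert-butyldimethylsilyloxy)hexahydro-2H-cyclopenta[b]furan-2-ol (both anomers) | OC1C[C@@H]2[C@@H](CC[C@@H](O[Si](C)(C)C(C)(C)C)CCC[C@@H](C)O[Si](C)(C)C(C)(C)C)[C@H](O[Si](C)(C)C(C)(C)C)C[C@@H]2O1 | intermediate
19 | (4-carboxybutyl)triphenylphosphonium bromide | [Br-].OC(=O)CCCC[P+](c1ccccc1)(c1ccccc1)c1ccccc1 | starting material
20 | potassium 5-(triphenylphosphoranylidene)pentanoate | [K+].[O-]C(=O)CCCC=P(c1ccccc1)(c1ccccc1)c1ccccc1 | intermediate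
21 | (Z)-7-[(1R,2R,3R,5S)-2-[(3S,7R)-3,7-bis(tert-butyldimethylsilyloxy)octyl]-3-(tert-butyldimethylsilyloxy)-5-hydroxycyclopentyl]hept-5-enoic acid | C[C@@H](O[Si](C)(C)C(C)(C)C)CCC[C@H](O[Si](C)(C)C(C)(C)C)CC[C@H]1[C@H](O[Si](C)(C)C(C)(C)C)C[C@H](O)[C@@H]1C/C=C\CCCC(=O)O | intermediate
22 | (Z)-7-[(1R,2R,3R)-2-[(3S,7R)-3,7-bis(tert-butyldimethylsilyloxy)octyl]-3-(tert-butyldimethylsilyloxy)-5-oxocyclopentyl]hept-5-enoic acid | C[C@@H](O[Si](C)(C)C(C)(C)C)CCC[C@H](O[Si](C)(C)C(C)(C)C)CC[C@H]1[C@H](O[Si](C)(C)C(C)(C)C)CC(=O)[C@@H]1C/C=C\CCCC(=O)O | intermediate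
23 | (Z)-7-[(1R,2R,3R)-3-hydroxy-2-[(3S,7R)-3,7-dihydroxyoctyl]-5-oxocyclopentyl]hept-5-enoic acid | C[C@@H](O)CCC[C@H](O)CC[C@H]1[C@H](O)CC(=O)[C@@H]1C/C=C\CCCC(=O)O | target

Total step count: 15 (steps 1–3 ring fragment, steps 4–7 chain fragment, step 8 union, steps 9–15 elaboration).
Longest linear sequence: 12 steps, from (R)-propylene oxide 6 through steps 4–15; the ring branch from 1 is 11 steps.

Steps most likely to fail

Step 8. What may go wrong: hydrogen transfer from the stannane to the C12 radical before it meets the acceptor, addition of stannyl radicals to the triple bond, and chain oligomerisation of the cross-conjugated acceptor at 80 °C. The fallback sets out from 5 and runs the same cyclisation–capture with N-methoxy-N-methylacrylamide (C=CC(=O)N(C)OC, 5 equiv), an acceptor without an alkyne. This should give the Weinreb amide 3-[(3aR,4R,5R,6aS)-5-(tert-butyldimethylsilyloxy)-2-ethoxyhexahydro-2H-cyclopenta[b]furan-4-yl]-N-methoxy-N-methylpropanamide F1. The lithium acetylide 11, made from 9 and n-BuLi in THF at −78 °C, is then added to F1 (−78 to 0 °C); the chelated adduct collapses on work-up to the ynone, and the route is rejoined at 14. Steps 6 and 7 are then not needed.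

Step 13. What may go wrong: in the strongly basic medium the C11 silyl group may wander to the neighbouring cis C9 alkoxide, and the lactolate may open too slowly for the olefination to go to completion. The fallback sets out from 18 and removes all three silyl groups with aqueous HCl in THF to give the lactol triol (3aR,4R,5R,6aS)-4-[(3S,7R)-3,7-dihydroxyoctyl]hexahydro-2H-cyclopenta[b]furan-2,5-diol F2. The Wittig reaction of this silyl-free lactol with excess ylide 20 should give the tetraol acid 13,14-dihydro-19(R)-hydroxy-PGF2α F3. TBSCl (about 4.2 equiv) and imidazole in DMF at 0 °C then silylate the carboxyl group and the more accessible hydroxyls at C11, C15 and C19, leaving the C9 hydroxyl, which is hindered by the cis C8 chain, to give the tert-butyldimethylsilyl ester of 21 F4. Its silyl ester is cleaved with K2CO3 in aqueous MeOH/THF at 0 °C, and the route is rejoined at 21.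

Step 12. What may go wrong: the acidity needed to ionise the acetal may also strip silyl ethers, or hydrolysis may stall under conditions mild enough to keep them. The fallback sets out from 17 and oxidises the acetal directly with m-CPBA and catalytic BF3·OEt2 in dry CH2Cl2 at 0 °C to the γ-lactone (3aR,4R,5R,6aS)-4-[(3S,7R)-3,7-bis(tert-butyldimethylsilyloxy)octyl]-5-(tert-butyldimethylsilyloxy)hexahydro-2H-cyclopenta[b]furan-2-one F5. Half-reduction of F5 with i-Bu2AlH in toluene at −78 °C rejoins the route at 18.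

Further compounds
F1 | step 8 | 3-[(3aR,4R,5R,6aS)-5-(tert-butyldimethylsilyloxy)-2-ethoxyhexahydro-2H-cyclopenta[b]furan-4-yl]-N-methoxy-N-methylpropanamide | CCOC1C[C@@H]2[C@@H](CCC(=O)N(C)OC)[C@H](O[Si](C)(C)C(C)(C)C)C[C@@H]2O1
F2 | step 13 | (3aR,4R,5R,6aS)-4-[(3S,7R)-3,7-dihydroxyoctyl]hexahydro-2H-cyclopenta[b]furan-2,5-diol | OC1C[C@@H]2[C@@H](CC[C@@H](O)CCC[C@@H](C)O)[C@H](O)C[C@@H]2O1
F3 | step 13 | (Z)-7-[(1R,2R,3R,5S)-3,5-dihydroxy-2-[(3S,7R)-3,7-dihydroxyoctyl]cyclopentyl]hept-5-enoic acid | C[C@@H](O)CCC[C@H](O)CC[C@H]1[C@H](O)C[C@H](O)[C@@H]1C/C=C\CCCC(=O)O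
F4 | step 13 | tert-butyldimethylsilyl (Z)-7-[(1R,2R,3R,5S)-2-[(3S,7R)-3,7-bis(tert-butyldimethylsilyloxy)octyl]-3-(tert-butyldimethylsilyloxy)-5-hydroxycyclopentyl]hept-5-enoate | C[C@@H](O[Si](C)(C)C(C)(C)C)CCC[C@H](O[Si](C)(C)C(C)(C)C)CC[C@H]1[C@H](O[Si](C)(C)C(C)(C)C)C[C@H](O)[C@@H]1C/C=C\CCCC(=O)O[Si](C)(C)C(C)(C)C
F5 | step 12 | (3aR,4R,5R,6aS)-4-[(3S,7R)-3,7-bis(tert-butyldimethylsilyloxy)octyl]-5-(tert-butyldimethylsilyloxy)hexahydro-2H-cyclopenta[b]furan-2-one | O=C1C[C@@H]2[C@@H](CC[C@@H](O[Si](C)(C)C(C)(C)C)CCC[C@@H](C)O[Si](C)(C)C(C)(C)C)[C@H](O[Si](C)(C)C(C)(C)C)C[C@@H]2O1
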